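## Retrosynthetic overview
1. C3–C1' bond: a late Suzuki coupling joins a 3-chloro bicyclic core to a (1E,3E,5S)-dienylboronate made from (S)-2-methylbutan-1-ol.
2. C5(OH)CO2Me comes from a 5-methylidene ring B by dihydroxylation anti to the C6 silyl ether, then CH2OH → CO2Me. This gives the trans-diol.
3. Ring B: the C7–C7a bond is made by Parham cyclisation of the bromopyridine onto the dioxolanone carbonyl, and the auxiliary carbon leaves in the same step.
4. Key C5–C6 bond: an intermolecular aldol of the (R)-lactic acid dioxolanone enolate with 5-bromo-2-chloropyridine-4-carbaldehyde sets C6.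
5. Ring order: pyridine ring A is bought, the temporary dioxolanone ring is made first, and carbocyclic ring B is closed last.

Assumption: the SMILES is read as (5R,6S) with the two ring hydroxyls trans (5-OH cis to 6-CH3), 5'S and 1'E,3'E. Atom numbers follow cyclopenta[c]pyridine (N2, C3 bears the side chain, C5 the ester, C7 the ketone).

## Route

Step 1
Reactants: 1 (R)-lactic acid; 2 pivalaldehyde
Product: 3 (2R,5R)-2-tert-butyl-5-methyl-1,3-dioxolan-4-one (cis isomer)
Conditions: p-TsOH·H2O (cat.), H2SO4 (cat.), pentane, reflux, Dean–Stark trap; crystallisation from pentane, −78 °C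
Reagents that add atoms: none
Why: Acid-catalysed acetalisation with azeotropic water removal (first stage of Seebach's self-regeneration of stereocentres) is reversible, so the new acetal carbon C2 settles mainly as the cis isomer (about 4:1) with tert-butyl and methyl on the same ring face, i.e. 2R under control of the 5R lactate centre, and cold crystallisation removes the trans isomer.

Step 2
Reactants: 4 5-bromo-2-chloropyridine
Product: 6 5-bromo-2-chloropyridine-4-carbaldehyde, via 5-bromo-2-chloro-4-lithiopyridine 5 (not isolated)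
Conditions: LiN(iPr)2 (1.05 equiv), THF, −78 °C, 30 min; DMF (1.5 equiv), −78 °C; AcOH quench
Reagents that add atoms: N,N-dimethylformamide (DMF), CN(C)C=O
Why: Directed ortho-lithiation followed by formylation: the hindered amide base removes H4, which is acidified by the adjacent bromine and is the established deprotonation site of this pyridine, and at −78 °C anion 5 is trapped by DMF before halogen migration can start.

Step 3
Reactants: 3 (2R,5R)-2-tert-butyl-5-methyl-1,3-dioxolan-4-one; 6 5-bromo-2-chloropyridine-4-carbaldehyde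
Product: 8 (2R,5S)-5-[(5-bromo-2-chloropyridin-4-yl)(hydroxy)methyl]-2-tert-butyl-5-methyl-1,3-dioxolan-4-one (both carbinol epimers), via lithium dioxolanone enolate 7 (not isolated)
Conditions: 3, LiN(iPr)2 (1.05 equiv), THF, −78 °C, 45 min; 6, −78 °C, 1 h; AcOH quench at −78 °C
Reagents that add atoms: none
Why: Intermolecular aldol addition of a lithium ester enolate to a non-enolisable aldehyde: in the flat enolate 7 only the acetal centre survives and its tert-butyl group shields one face, so the aldehyde bonds to the opposite face where the hydrogen used to be (net retention, 5R becomes 5S only through the priority rules), which fixes the future C6 as S, while the secondary carbinol centre forms as a mixture that is erased in step 4.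

Step 4
Reactants: 8 aldol adduct
Product: 9 (2R,5S)-5-(5-bromo-2-chloropyridine-4-carbonyl)-2-tert-butyl-5-methyl-1,3-dioxolan-4-one
Conditions: Dess–Martin periodinane (1.3 equiv), CH2Cl2, 0 °C → rt
Reagents that add atoms: none
Why: Dess–Martin oxidation works on hindered secondary alcohols under nearly neutral conditions that leave the acetal, the lactone and both halogens alone, and the ketone has no α-hydrogen so the quaternary centre cannot epimerise.

Step 5
Reactants: 9 aryl ketone
Product: 10 (2R,5S)-5-[1-(5-bromo-2-chloropyridin-4-yl)-1-hydroxyethyl]-2-tert-butyl-5-methyl-1,3-dioxolan-4-one (both carbinol epimers)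
Conditions: MeMgBr (1.2 equiv), THF, −78 °C; AcOH quench at −78 °C
Reagents that add atoms: methylmagnesium bromide, C[Mg]Br
Why: Chemoselective Grignard 1,2-addition: the ketone, activated by the electron-poor pyridine and the α-oxygen, reacts at −78 °C far faster than the lactone carbonyl, MeMgBr does not undergo halogen–metal exchange, the cold acid quench stops retro-aldol cleavage of the alkoxide, and the new tertiary carbinol centre (mixture) is erased in step 6.

Step 6
Reactants: 10 tertiary alcohol
Product: 12 (2R,5S)-5-[1-(5-bromo-2-chloropyridin-4-yl)ethenyl]-2-tert-butyl-5-methyl-1,3-dioxolan-4-one, via chlorosulfite ester 11 (not isolated)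
Conditions: SOCl2 (3 equiv), pyridine, 0 °C → rt
Reagents that add atoms: none
Why: Dehydration by E2 elimination of chlorosulfite 11: the carbinol carbon is flanked by an aromatic carbon, a quaternary carbon and the methyl group, so only the methyl group can lose a proton and the 1,1-disubstituted alkene is the sole possible regioisomer, while the electron-poor pyridyl group disfavours ionisation and chloride substitution.

Step 7
Reactants: 12 bromo alkene
Product: 15 (S)-3-chloro-6-hydroxy-6-methyl-5-methylidene-5,6-dihydro-7H-cyclopenta[c]pyridin-7-one, via aryllithium 13 (not isolated), via lithium hemiketal 14 (not isolated)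
Conditions: n-BuLi (1.05 equiv, slow addition), THF, −95 → −78 °C, 30 min; AcOH at −78 °C, then rt
Reagents that add atoms: none
Why: Parham cyclisation: bromine–lithium exchange on the bromopyridine outruns addition of n-BuLi to the hindered lactone at this temperature, aryllithium 13 closes five-membered ring B on the only carbonyl within reach, hemiketal salt 14 is stable at −78 °C and so shields the nascent ketone from over-addition, and protonation makes it shed the acetal carbon without touching C6.

Step 8
Reactants: 15 hydroxy ketone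
Product: 16 (S)-6-(tert-butyldimethylsilyloxy)-3-chloro-6-methyl-5-methylidene-5,6-dihydro-7H-cyclopenta[c]pyridin-7-one
Conditions: TBSOTf (1.5 equiv), 2,6-lutidine (2.5 equiv), CH2Cl2, 0 °C → rt
Reagents that add atoms: tert-butyldimethylsilyl triflate (TBSOTf), CC(C)(C)[Si](C)(C)OS(=O)(=O)C(F)(F)F
Why: Silyl triflate silylation reaches tertiary alcohols, the ketone has no α-hydrogen so no silyl enol ether can form, and the bulky ether blocks α-ketol rearrangement and covers one face of ring B for step 9.

Step 9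
Reactants: 16 silyl ether
Product: 17 (5S,6S)-6-(tert-butyldimethylsilyloxy)-3-chloro-5-hydroxy-5-(hydroxymethyl)-6-methyl-5,6-dihydro-7H-cyclopenta[c]pyridin-7-one
Conditions: OsO4 (4 mol %), NMO (2 equiv), acetone/H2O 5:1, rt; chromatography
Reagents that add atoms: osmium tetroxide (catalytic oxygen carrier), O=[Os](=O)(=O)=O; N-methylmorpholine N-oxide (NMO), C[N+]1([O-])CCOCC1; water, O
Why: Upjohn syn-dihydroxylation under substrate control: ring B is flat and C6 holds a methyl group on one face and the large silyloxy group on the other, so OsO4 attacks the exocyclic alkene anti to the allylic oxygen (Kishi's empirical rule reinforced by the bulk of the silyl group), which places the new C5 hydroxyl trans to the C6 oxygen and cis to the methyl group, and any minor epimer is removed on silica.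

Step 10
Reactants: 17 diol
Product: 18 (5R,6S)-6-(tert-butyldimethylsilyloxy)-3-chloro-5-hydroxy-6-methyl-7-oxo-6,7-dihydro-5H-cyclopenta[c]pyridine-5-carbaldehyde
Conditions: IBX (1.8 equiv), DMSO, rt
Reagents that add atoms: none
Why: IBX oxidation takes 1,2-diols to α-hydroxy carbonyl compounds without C–C cleavage, only the primary carbinol can be oxidised, and the neutral medium triggers neither silyl migration nor retro-aldol opening of the β-hydroxy ketone (the descriptor at C5 changes to R only through the priority rules).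

Step 11
Reactants: 18 hydroxy aldehyde
Product: 19 (5R,6S)-6-(tert-butyldimethylsilyloxy)-3-chloro-5-hydroxy-6-methyl-7-oxo-6,7-dihydro-5H-cyclopenta[c]pyridine-5-carboxylic acid
Conditions: NaClO2 (3 equiv), NaH2PO4 (3 equiv), 2-methylbut-2-ene (10 equiv), t-BuOH/H2O, 0 °C → rt
Reagents that add atoms: sodium chlorite, [Na+].[O-]Cl=O
Why: Pinnick oxidation converts the non-enolisable aldehyde to the acid at about pH 4, conditions under which the tertiary silyl ether, the ketone and both stereocentres are untouched, and no alkene is left in the substrate to be chlorinated.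

Step 12
Reactants: 19 hydroxy acid
Product: 20 methyl (5R,6S)-6-(tert-butyldimethylsilyloxy)-3-chloro-5-hydroxy-6-methyl-7-oxo-6,7-dihydro-5H-cyclopenta[c]pyridine-5-carboxylate
Conditions: TMSCHN2 (1.3 equiv), toluene/MeOH 4:1, 0 °C
Reagents that add atoms: (trimethylsilyl)diazomethane, C[Si](C)(C)C=[N+]=[N-]
Why: Diazoalkane O-methylation esterifies the hindered acid at the carboxylate oxygen without any base, so steric crowding at C5 is irrelevant and the base-labile β-hydroxy ketone is safe.

Step 13
Reactants: 20 hydroxy ester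
Product: 21 methyl (5R,6S)-6-(tert-butyldimethylsilyloxy)-3-chloro-6-methyl-7-oxo-5-(triethylsilyloxy)-6,7-dihydro-5H-cyclopenta[c]pyridine-5-carboxylate
Conditions: TESOTf (2 equiv), 2,6-lutidine (3 equiv), CH2Cl2, 0 °C → rt
Reagents that add atoms: triethylsilyl triflate (TESOTf), CC[Si](CC)(CC)OS(=O)(=O)C(F)(F)F
Why: Silyl triflate silylation masks the C5 hydroxyl so that the base of step 21 cannot form the alkoxide whose retro-aldol ring opening would scramble C5 and C6.

Step 14
Reactants: 22 (S)-2-methylbutan-1-ol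
Product: 23 (S)-2-methylbutanal
Conditions: TEMPO (1 mol %), KBr (10 mol %), NaOCl (1.1 equiv, pH 9.5), CH2Cl2/H2O, 0 °C; distillation
Reagents that add atoms: none
Why: Anelli oxidation (oxoammonium catalysis) is complete within minutes at 0 °C and stops at the aldehyde, which keeps the enolisable α-stereocentre from racemising.

Step 15
Reactants: 23 (S)-2-methylbutanal
Product: 24 ethyl (2E,4S)-2,4-dimethylhex-2-enoate
Conditions: Ph3P=C(CH3)CO2Et (1.1 equiv), CH2Cl2, rt, 16 h
Reagents that add atoms: ethyl 2-(triphenylphosphoranylidene)propanoate, CCOC(=O)C(C)=P(c1ccccc1)(c1ccccc1)c1ccccc1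
Why: Wittig olefination with a stabilised ylide gives the E-trisubstituted enoate (E:Z at least 95:5), and the ylide is too weak a base to epimerise the aldehyde.

Step 16
Reactants: 24 enoate
Product: 25 (2E,4S)-2,4-dimethylhex-2-en-1-ol
Conditions: iBu2AlH (2.2 equiv), CH2Cl2, −78 °C; aq KNaC4H4O6 work-up
Reagents that add atoms: none
Why: Hydride reduction of an enoate with iBu2AlH proceeds by clean 1,2-delivery to the allylic alcohol and leaves the alkene geometry and the stereocentre unchanged.

Step 17
Reactants: 25 allylic alcohol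
Product: 26 (2E,4S)-2,4-dimethylhex-2-enal
Conditions: MnO2 (15 equiv), CH2Cl2, rt
Reagents that add atoms: none
Why: Allylic oxidation with MnO2 is selective, neutral and heterogeneous, so neither E/Z isomerisation nor γ-deprotonation at the stereocentre takes place.

Step 18
Reactants: 26 enal
Product: 27 (3E,5S)-1,1-dibromo-3,5-dimethylhepta-1,3-diene
Conditions: CBr4 (2 equiv), PPh3 (4 equiv), CH2Cl2, 0 °C
Reagents that add atoms: carbon tetrabromide, BrC(Br)(Br)Br
Why: First stage of the Corey–Fuchs homologation, a Wittig-type dibromo-olefination that works well on enals under non-basic conditions.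

Step 19
Reactants: 27 dibromodiene
Product: 29 (3E,5S)-3,5-dimethylhept-3-en-1-yne, via lithium acetylide 28 (not isolated)
Conditions: n-BuLi (2.1 equiv), THF, −78 → 0 °C; H2O; handled as a concentrated solution (volatile)
Reagents that add atoms: none
Why: Second stage of the Corey–Fuchs homologation: elimination and bromine–lithium exchange give acetylide 28, which is simply protonated, and the remote allylic stereocentre is not acidic enough to be touched at low temperature.

Step 20
Reactants: 29 enyne
Product: 30 2-[(1E,3E,5S)-3,5-dimethylhepta-1,3-dien-1-yl]-4,4,5,5-tetramethyl-1,3,2-dioxaborolane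
Conditions: pinacolborane (1.2 equiv), Cp2ZrHCl (10 mol %), Et3N (10 mol %), neat, 60 °C
Reagents that add atoms: pinacolborane, [H]B1OC(C)(C)C(C)(C)O1
Why: Zirconium-catalysed hydroboration adds H and B syn across the terminal alkyne with boron on the terminal carbon, which sets the 1E geometry, while the trisubstituted alkene is too hindered to react.

Step 21
Reactants: 21 bis-silyl chloropyridine; 30 dienylboronate
Product: 31 methyl (5R,6S)-6-(tert-butyldimethylsilyloxy)-3-[(1E,3E,5S)-3,5-dimethylhepta-1,3-dien-1-yl]-6-methyl-7-oxo-5-(triethylsilyloxy)-6,7-dihydro-5H-cyclopenta[c]pyridine-5-carboxylate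
Conditions: Pd(dppf)Cl2 (5 mol %), K3PO4 (2 equiv), 1,4-dioxane/H2O 9:1, 70 °C
Reagents that add atoms: none
Why: Suzuki–Miyaura coupling: the C–Cl bond next to nitrogen and para to the ketone adds readily to zerovalent palladium, the alkenyl group is transferred with retention of its E geometry, and the fully substituted, doubly silylated ring B offers the base neither an acidic hydrogen nor a free hydroxyl.

Step 22
Reactants: 31 bis-silyl ether
Product: 32 methyl (5R,6S)-3-[(1E,3E,5S)-3,5-dimethylhepta-1,3-dien-1-yl]-5,6-dihydroxy-6-methyl-7-oxo-6,7-dihydro-5H-cyclopenta[c]pyridine-5-carboxylate (target)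
Conditions: HF·pyridine, pyridine, THF, 0 °C → rt (plastic vessel); pH 7 buffer work-up
Reagents that add atoms: none
Why: Fluoride-driven desilylation in a mildly acidic medium cleaves both Si–O bonds with retention at carbon and avoids the alkoxide conditions that would cause retro-aldol or α-ketol scrambling, while the electron-poor carbinol carbons do not ionise.

## Compound list
1 | (R)-lactic acid | C[C@@H](O)C(=O)O | starting material
2 | pivalaldehyde | CC(C)(C)C=O | starting material
3 | (2R,5R)-2-tert-butyl-5-methyl-1,3-dioxolan-4-one | C[C@H]1O[C@@H](C(C)(C)C)OC1=O | intermediate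
4 | 5-bromo-2-chloropyridine | Clc1ccc(Br)cn1 | starting material
5 | 5-bromo-2-chloro-4-lithiopyridine (not isolated) | [Li]c1cc(Cl)ncc1Br | intermediate
6 | 5-bromo-2-chloropyridine-4-carbaldehyde | O=Cc1cc(Cl)ncc1Br | intermediate
7 | lithium (R)-2-tert-butyl-5-methyl-1,3-dioxol-4-olate (not isolated) | CC1=C(O[Li])O[C@H](C(C)(C)C)O1 | intermediate
8 | (2R,5S)-5-[(5-bromo-2-chloropyridin-4-yl)(hydroxy)methyl]-2-tert-butyl-5-methyl-1,3-dioxolan-4-one, carbinol epimers | C[C@@]1(C(O)c2cc(Cl)ncc2Br)O[C@@H](C(C)(C)C)OC1=O | intermediate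
9 | (2R,5S)-5-(5-bromo-2-chloropyridine-4-carbonyl)-2-tert-butyl-5-methyl-1,3-dioxolan-4-one | C[C@@]1(C(=O)c2cc(Cl)ncc2Br)O[C@@H](C(C)(C)C)OC1=O | intermediate
10 | (2R,5S)-5-[1-(5-bromo-2-chloropyridin-4-yl)-1-hydroxyethyl]-2-tert-butyl-5-methyl-1,3-dioxolan-4-one, carbinol epimers | C[C@@]1(C(C)(O)c2cc(Cl)ncc2Br)O[C@@H](C(C)(C)C)OC1=O | intermediate
11 | chlorosulfite ester of 10 (not isolated) | C[C@@]1(C(C)(OS(=O)Cl)c2cc(Cl)ncc2Br)O[C@@H](C(C)(C)C)OC1=O | intermediate
12 | (2R,5S)-5-[1-(5-bromo-2-chloropyridin-4-yl)ethenyl]-2-tert-butyl-5-methyl-1,3-dioxolan-4-one | C[C@@]1(C(=C)c2cc(Cl)ncc2Br)O[C@@H](C(C)(C)C)OC1=O | intermediate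
13 | aryllithium from 12, lithium in place of bromine (not isolated) | C[C@@]1(C(=C)c2cc(Cl)ncc2[Li])O[C@@H](C(C)(C)C)OC1=O | intermediate
14 | lithium hemiketal, ring B closed with the dioxolane still cis-fused across C6–C7 (not isolated) | C[C@@]12O[C@@H](C(C)(C)C)O[C@]1(O[Li])c3cnc(Cl)cc3C2=C | intermediate
15 | (S)-3-chloro-6-hydroxy-6-methyl-5-methylidene-5,6-dihydro-7H-cyclopenta[c]pyridin-7-one | Clc1cc2c(cn1)C(=O)[C@@](C)(O)C2=C | intermediate
16 | (S)-6-(tert-butyldimethylsilyloxy)-3-chloro-6-methyl-5-methylidene-5,6-dihydro-7H-cyclopenta[c]pyridin-7-one | Clc1cc2c(cn1)C(=O)[C@@](C)(O[Si](C)(C)C(C)(C)C)C2=C | intermediate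
17 | (5S,6S)-6-(tert-butyldimethylsilyloxy)-3-chloro-5-hydroxy-5-(hydroxymethyl)-6-methyl-5,6-dihydro-7H-cyclopenta[c]pyridin-7-one | Clc1cc2c(cn1)C(=O)[C@@](C)(O[Si](C)(C)C(C)(C)C)[C@@]2(O)CO | intermediate
18 | (5R,6S)-6-(tert-butyldimethylsilyloxy)-3-chloro-5-hydroxy-6-methyl-7-oxo-6,7-dihydro-5H-cyclopenta[c]pyridine-5-carbaldehyde | Clc1cc2c(cn1)C(=O)[C@@](C)(O[Si](C)(C)C(C)(C)C)[C@@]2(O)C=O | intermediate
19 | (5R,6S)-6-(tert-butyldimethylsilyloxy)-3-chloro-5-hydroxy-6-methyl-7-oxo-6,7-dihydro-5H-cyclopenta[c]pyridine-5-carboxylic acid | Clc1cc2c(cn1)C(=O)[C@@](C)(O[Si](C)(C)C(C)(C)C)[C@@]2(O)C(=O)O | intermediate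
20 | methyl (5R,6S)-6-(tert-butyldimethylsilyloxy)-3-chloro-5-hydroxy-6-methyl-7-oxo-6,7-dihydro-5H-cyclopenta[c]pyridine-5-carboxylate | Clc1cc2c(cn1)C(=O)[C@@](C)(O[Si](C)(C)C(C)(C)C)[C@@]2(O)C(=O)OC | intermediate
21 | methyl (5R,6S)-6-(tert-butyldimethylsilyloxy)-3-chloro-6-methyl-7-oxo-5-(triethylsilyloxy)-6,7-dihydro-5H-cyclopenta[c]pyridine-5-carboxylate | Clc1cc2c(cn1)C(=O)[C@@](C)(O[Si](C)(C)C(C)(C)C)[C@@]2(O[Si](CC)(CC)CC)C(=O)OC | intermediate
22 | (S)-2-methylbutan-1-ol | CC[C@H](C)CO | starting material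
23 | (S)-2-methylbutanal | CC[C@H](C)C=O | intermediate
24 | ethyl (2E,4S)-2,4-dimethylhex-2-enoate | CC[C@H](C)/C=C(C)/C(=O)OCC | intermediate
25 | (2E,4S)-2,4-dimethylhex-2-en-1-ol | CC[C@H](C)/C=C(C)/CO | intermediate
26 | (2E,4S)-2,4-dimethylhex-2-enal | CC[C@H](C)/C=C(C)/C=O | intermediate
27 | (3E,5S)-1,1-dibromo-3,5-dimethylhepta-1,3-diene | CC[C@H](C)/C=C(C)/C=C(Br)Br | intermediate
28 | lithium (3E,5S)-3,5-dimethylhept-3-en-1-yn-1-ide (not isolated) | CC[C@H](C)/C=C(C)/C#C[Li] | intermediate
29 | (3E,5S)-3,5-dimethylhept-3-en-1-yne | CC[C@H](C)/C=C(C)/C#C | intermediate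
30 | 2-[(1E,3E,5S)-3,5-dimethylhepta-1,3-dien-1-yl]-4,4,5,5-tetramethyl-1,3,2-dioxaborolane | CC[C@H](C)/C=C(C)/C=C/B1OC(C)(C)C(C)(C)O1 | intermediate
31 | methyl (5R,6S)-6-(tert-butyldimethylsilyloxy)-3-[(1E,3E,5S)-3,5-dimethylhepta-1,3-dien-1-yl]-6-methyl-7-oxo-5-(triethylsilyloxy)-6,7-dihydro-5H-cyclopenta[c]pyridine-5-carboxylate | CC[C@H](C)/C=C(C)/C=C/c1cc2c(cn1)C(=O)[C@@](C)(O[Si](C)(C)C(C)(C)C)[C@@]2(O[Si](CC)(CC)CC)C(=O)OC | intermediate
32 | methyl (5R,6S)-3-[(1E,3E,5S)-3,5-dimethylhepta-1,3-dien-1-yl]-5,6-dihydroxy-6-methyl-7-oxo-6,7-dihydro-5H-cyclopenta[c]pyridine-5-carboxylate (CNP0086933.1) | CC[C@H](C)/C=C(C)/C=C/c1cc2c(cn1)C(=O)[C@@](C)(O)[C@@]2(O)C(=O)OC | target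

## Step count and weak points
Total steps: 22. The longest linear sequence is 14 steps: step 1 or step 2, then steps 3–13, 21 and 22. The side-chain branch (steps 14–20) is 7 steps before the coupling.

**Step 7 (Parham cyclisation).** n-BuLi could attack the lactone carbonyl or the vinylpyridine unit, and the aldehyde released from the auxiliary could trap organometal. The fallback sets out from 12 and comes back at 16, by-passing 15.
- The auxiliary is removed first with K2CO3 in MeOH at 0 °C. This gives methyl (S)-3-(5-bromo-2-chloropyridin-4-yl)-2-hydroxy-2-methylbut-3-enoate F1.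
- TBSOTf/2,6-lutidine converts it into methyl (S)-3-(5-bromo-2-chloropyridin-4-yl)-2-(tert-butyldimethylsilyloxy)-2-methylbut-3-enoate F2.
- Bromine–magnesium exchange with iPrMgCl·LiCl (THF, −15 °C) then closes ring B on the plain methyl ester. The metal is milder and no aldehyde is released in the flask.

**Step 9 (facial selectivity of the dihydroxylation, the only source of C5).** The fallback creates C5 in the aldol itself. It sets out from 4 and 3 and comes back at 21.
- Compound 4 is lithiated to 5 as in step 2 and quenched with excess dimethyl oxalate. This gives methyl 2-(5-bromo-2-chloropyridin-4-yl)-2-oxoacetate F3.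
- Enolate 7 (from 3) adds to the keto group at −78 °C, again anti to the tert-butyl group, so C6 stays secure.
- The two C5 epimers are separated on silica, with the assignment made by NOE after ring closure. The wanted one is methyl (R)-2-(5-bromo-2-chloropyridin-4-yl)-2-[(2R,4S)-2-tert-butyl-4-methyl-5-oxo-1,3-dioxolan-4-yl]-2-hydroxyacetate F4.
- TESOTf/2,6-lutidine gives its triethylsilyl ether, methyl (R)-2-(5-bromo-2-chloropyridin-4-yl)-2-[(2R,4S)-2-tert-butyl-4-methyl-5-oxo-1,3-dioxolan-4-yl]-2-(triethylsilyloxy)acetate F5.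
- n-BuLi under the conditions of step 7 closes ring B to methyl (5R,6S)-3-chloro-6-hydroxy-6-methyl-7-oxo-5-(triethylsilyloxy)-6,7-dihydro-5H-cyclopenta[c]pyridine-5-carboxylate F6.
- TBSOTf/2,6-lutidine then gives 21.

**Step 13 (silylation of the very crowded C5 hydroxyl, needed for the basic coupling).** The fallback drops this protection and couples without base. It sets out from 20 and 29 and comes back at 32.
- Hydrostannation of 29 (Bu3SnH, PdCl2(PPh3)2 2 mol %, THF, 0 °C) gives tributyl[(1E,3E,5S)-3,5-dimethylhepta-1,3-dien-1-yl]stannane F7.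
- Neutral Stille coupling with 20 (Pd(PPh3)4 5 mol %, toluene, 100 °C) gives methyl (5R,6S)-6-(tert-butyldimethylsilyloxy)-3-[(1E,3E,5S)-3,5-dimethylhepta-1,3-dien-1-yl]-5-hydroxy-6-methyl-7-oxo-6,7-dihydro-5H-cyclopenta[c]pyridine-5-carboxylate F8.
- HF·pyridine, as in step 22, then gives 32.

## Further compounds
F1 | step 7 | methyl (S)-3-(5-bromo-2-chloropyridin-4-yl)-2-hydroxy-2-methylbut-3-enoate | C=C(c1cc(Cl)ncc1Br)[C@](C)(O)C(=O)OC
F2 | step 7 | methyl (S)-3-(5-bromo-2-chloropyridin-4-yl)-2-(tert-butyldimethylsilyloxy)-2-methylbut-3-enoate | C=C(c1cc(Cl)ncc1Br)[C@](C)(O[Si](C)(C)C(C)(C)C)C(=O)OC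
F3 | step 9 | methyl 2-(5-bromo-2-chloropyridin-4-yl)-2-oxoacetate | COC(=O)C(=O)c1cc(Cl)ncc1Br
F4 | step 9 | methyl (R)-2-(5-bromo-2-chloropyridin-4-yl)-2-[(2R,4S)-2-tert-butyl-4-methyl-5-oxo-1,3-dioxolan-4-yl]-2-hydroxyacetate | C[C@@]1([C@@](O)(C(=O)OC)c2cc(Cl)ncc2Br)O[C@@H](C(C)(C)C)OC1=O
F5 | step 9 | methyl (R)-2-(5-bromo-2-chloropyridin-4-yl)-2-[(2R,4S)-2-tert-butyl-4-methyl-5-oxo-1,3-dioxolan-4-yl]-2-(triethylsilyloxy)acetate | C[C@@]1([C@@](O[Si](CC)(CC)CC)(C(=O)OC)c2cc(Cl)ncc2Br)O[C@@H](C(C)(C)C)OC1=O
F6 | step 9 | methyl (5R,6S)-3-chloro-6-hydroxy-6-methyl-7-oxo-5-(triethylsilyloxy)-6,7-dihydro-5H-cyclopenta[c]pyridine-5-carboxylate | Clc1cc2c(cn1)C(=O)[C@@](C)(O)[C@@]2(O[Si](CC)(CC)CC)C(=O)OC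
F7 | step 13 | tributyl[(1E,3E,5S)-3,5-dimethylhepta-1,3-dien-1-yl]stannane | CC[C@H](C)/C=C(C)/C=C/[Sn](CCCC)(CCCC)CCCC
F8 | step 13 | methyl (5R,6S)-6-(tert-butyldimethylsilyloxy)-3-[(1E,3E,5S)-3,5-dimethylhepta-1,3-dien-1-yl]-5-hydroxy-6-methyl-7-oxo-6,7-dihydro-5H-cyclopenta[c]pyridine-5-carboxylate | CC[C@H](C)/C=C(C)/C=C/c1cc2c(cn1)C(=O)[C@@](C)(O[Si](C)(C)C(C)(C)C)[C@@]2(O)C(=O)OC
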